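I count in fractions of the charge.

| flask | G | remark | time |
|---|---|---|---|
| alpha | 0.50 M | run made earlier |  |
| gamma | 1.1 M | run made earlier |  |
| flask | 0.75 M |  | 12 h |

| run | time / h | Z / % | G / % |
|---|---|---|---|
| alpha | 0.100 | 31.2 | 54.7 |
| alpha | 0.333 | 23.1 | 23.2 |
| alpha | 1.00 | 6.5 | 4.4 |
| alpha | 3.00 | 4.0 | 2.6 |
| alpha | 10.0 | 4.0 | 2.7 |
| gamma | 0.100 | 31.3 | 54.8 |
| gamma | 0.333 | 23.2 | 23.0 |
| gamma | 1.00 | 6.4 | 4.8 |
| gamma | 3.00 | 4.1 | 2.5 |
| gamma | 10.0 | 4.2 | 2.3 |

(scatter of a reading: 0.3 percentage points)

- the moment within 12 h at which there is most Z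
- the amount of Z, in percent of the G charged, at that time
- the first time at which Z reaches 9.8%, in the same percent, in min

- the numbers in the tables scatter by 0.3 percentage points (one standard deviation)
- steps under discussion: G <-> Z; G <-> J; Z <-> E

I define the charge-free constant of G as ln(1/fraction of G left) divided by the time. From the first reading it is 6.03 h⁻¹ in alpha and 6.01 h⁻¹ in gamma, although gamma holds 2.20 times the charge. The two constants agree, so the early loss of G is first order in G, and I put the flask at 0.75 M on the same fraction curve.

Z is made from G and then falls away; taking that fall to be about as fast as the loss of G, I set its top in the flask near 1/6.03 h⁻¹, that is 0.166 h, at about a third of the charge, which is the first Z reading of alpha. Counting the earliest G lost as Z, I reckon that Z reaches 9.8% at 1.03 min.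

The forecast, which also holds that “the kinetics are first order”, gives an earlier top than mine at 0.14 h, with 32%, and 0.95 min for the level. The flask gives 0.137 h, 32.7% and 0.936 min.

    G ⇌ Z (K = 1.70, k = 0.00200 s⁻¹)
    G ⇌ J (K = 2.60, k = 3.60 × 10⁻⁵ s⁻¹)
    Z ⇌ E (K = 22.0, k = 0.00170 s⁻¹)

At 0.137 h the flask holds G 46.3%, against 43.8% from 6.03 h⁻¹. The forward half-lives of G into Z alone and of Z into E alone are 0.096 h and 0.11 h, beside the 0.115 h that 6.03 h⁻¹ gives as a half-life, and the relaxation half-life of Z and E by that step alone, both ways together, 0.108 h, is short against 12 h. Read on 6.03 h⁻¹, the flask charged at 3.0 M should keep the same curve, and its Z tops at 32.7%.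

The data are calculated with constants of no real substance; scatter was added.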